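It is tempting to carry a percent slope from one flask to the next, but a percent is a share of the charge, and dawn holds less solid substrate than maple, 0.54 M against 0.81 M.

common to all: free catalyst 0.43 mol%

| run | solid substrate | coupling partner | temperature | remark | time |
|---|---|---|---|---|---|
| maple | 0.81 M | 1.8 equiv | 70 °C | run made earlier |  |
| dawn | 0.54 M | 1.80 equiv | 70 °C |  | 8.0 d |
| spring | 0.54 M | 1.80 equiv | 40 °C |  | 8.0 d |

maple run (percent of the solid substrate charged)

| time / d | product / % | solid substrate / % |
|---|---|---|
| 0.208 | 0.6 | 98.7 |
| 0.333 | 0.1 | 98.1 |
| 0.625 | 1.0 | 97.3 |
| 1.25 | 4.0 | 93.7 |
| 2.50 | 8.6 | 88.9 |

(readings scatter by 0.3 percentage points)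

- solid substrate is a solid; its amount is given per volume of the solution
- at the start none of the solid substrate is in solution
- what has only dissolved of solid substrate counts as not reacted
- the earlier runs do not show what temperature does; that part of a forecast is a guess
- no earlier run changes the charge of free catalyst; that part of a forecast is a guess

- the flask with the highest amount of product, in percent of the solid substrate charged ("all alike" if they lie within 1.5 percentage points) (dawn / spring / all alike)
- final product, as a percentage of the solid substrate charged, in dawn
- final product, as a percentage of the solid substrate charged, in spring

Between maple's last two readings, product grows by 0.0368 d⁻¹ as a fraction of maple's charge. We assume that this stream comes from a solid dissolving at a steady amount per litre per day, whatever the charge, which makes it zero order in the solid. Multiplying the slope by the ratio of the charges and by dawn's time gives 44.2%. This is the feed number, the share of a flask's charge that the stream passes in its time. We read dawn's product directly from it, since it stays below the whole charge.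

Is one number enough? On maple's last reading, slope times time gives 9.20% against 8.6% measured; the slope rests on two readings, each good to 0.3 percentage points, so this gap of 0.6 points does not measure a start-up delay. The number also contains no temperature, and the steady stream at a changed catalyst concentration remains our assumption. For spring we therefore have no reckoning of our own and accept the forecast's guess.

The forecast names dawn, with 28% there and 3% in spring, reasoning that “If rate scales with catalyst, percent conversion stays near 4 %/d”. For dawn, our 44.2% stands higher than its figure.

The flasks give dawn as the higher, with 43.3% in dawn and 6.10% in spring.

    coupling partner + catalyst intermediate B → catalyst intermediate C (k = 0.0632 L mol⁻¹ min⁻¹, Ea = 59.0 kJ mol⁻¹)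
    starting material + free catalyst → catalyst intermediate A (k = 0.385 L mol⁻¹ min⁻¹, Ea = 71.0 kJ mol⁻¹)
    catalyst intermediate A → catalyst intermediate B (k = 0.184 min⁻¹, Ea = 92.0 kJ mol⁻¹)
    solid substrate ⇌ starting material, rate k4*(cs4 - [starting material]) while solid is left; crystals form when [starting material] > cs4 (solubility = 0.190 M, k = 1.49 × 10⁻⁴ min⁻¹)
    catalyst intermediate D → free catalyst + product (k = 0.183 min⁻¹, Ea = 102 kJ mol⁻¹)
    catalyst intermediate C → catalyst intermediate D (k = 1.47 min⁻¹, Ea = 87.0 kJ mol⁻¹)
    (constants at 70 °C)

Dawn's feed number lies 0.90 points above its product. The neighbouring flask is dawn with 0.450 equiv of coupling partner. Its solid charge and time are dawn's, so the same reckoning again gives 44.2%, yet the neighbouring flask ends at 28.1%, which is 16 points lower. At 8.00 d, catalyst intermediate B holds 80.1% of the neighbouring flask's catalyst and free catalyst 14.5%, against 20.8% and 68.0% in dawn, and 38% of the neighbouring flask's coupling partner is left.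

The readings stem from a simulated flask with made-up constants; the scatter is artificial.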